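## Structural features

The target is a tetracyclic abietane. Ring C (C8, C9, C11–C14) is a p-benzoquinone with an acetoxy group on C12 and an isopropyl group on C13. It is fused through C8–C9 to ring B, whose C6=C7 double bond is conjugated with the quinone.

Ring B shares C5–C10 with the saturated ring A. A δ-lactone (C4–C19(=O)–O–C20–C10) spans the two β-axial positions of ring A. Ring A and the lactone therefore form a 3-oxabicyclo[3.3.1]nonan-2-one: the oxygen sits in the middle of the three-atom bridge, not on a bridgehead, and C5 is the one-atom bridge.

The three stereocentres C4, C5 and C10 are contiguous (4S,5R,10R). C4 and C10 are all-carbon quaternary bridgeheads, and H-5 is α, trans to the C20 bridge.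

The fragile parts are the acetate of a hydroxyquinone (a vinylogous anhydride) and the vinylquinone, which is a Michael acceptor and makes H-5 vinylogously acidic. Both belong at the very end, and base is to be avoided there.

The real difficulty is not ring C. It is the pair of 1,3-related quaternary carbons C4 and C10 on either side of C5. The key step exploits the loop C4–C19–(O)–C20–C10–C5. Removing the lactone oxygen and joining C19 to C20 gives a bicyclo[3.2.1]octene. Its five-membered ring is a cyclopentadiene retron, and its C1–C2–C3 bridge is a three-carbon cation.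

## Logic of the disconnections

**33 ⇒ 32 ⇒ 31 ⇒ 30.** The acetyl–O12 bond, the O12–CH3 bond and the two quinone C=O groups are traced back to three aryl methyl ethers.
- Reason: the labile functions come last.
- Gain: a robust arene carries the full oxidation level of ring C through the whole route.
- Demand: oxidative demethylation must give the para-quinone and spare C6=C7 and the lactone. The last methyl group must come off without base.

**30 ⇒ 29.** The C6=C7 π bond is removed.
- Reason: an electron-rich styrene would not survive ozone or a carbocation.
- Gain: ring B becomes an inert tether.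
- Demand: the dehydrogenation must start at C7–H and not at the isopropyl methine.

**29 ⇒ 26.** The C19–O–C20 linkage is taken out and C19 is joined to C20 as a silyl enol ether double bond.
- Reason: this contracts the oxabicyclononanone to a bicyclo[3.2.1]octene.
- Gain: a cycloaddition retron appears.
- Demand: the cleavage must put the acid level on C19 and the alcohol level on C20. The siloxy group on C19 guarantees this. A Baeyer–Villiger insertion on the corresponding ketone would instead place oxygen next to the quaternary C4.

**26 ⇒ 23.** A carbonyl group is added at C2.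
- Reason: it is the footprint of an oxyallyl unit.
- Gain: none in atoms, but ring A becomes accessible in one step.
- Demand: the ketone must be deoxygenated under conditions that leave a silyl enol ether intact.

**23 ⇒ 16 + 20.** C3–C4 and C1–C10 are cut.
- Reason: both quaternary bridgeheads and ring A fall in one operation.
- Gain: a planar diene with one stereocentre and a symmetric C3 unit.
- Demand: (4+3) periselectivity, and attack on the diene face that carries H-5.

**20 ⇒ 17 + 18.** The C–C bond between the carbonyl carbon and the future methylene is cut, and silicon is moved from oxygen back to carbon.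
- Reason: enolisation of the parent chloroketone would go towards the chlorinated carbon.
- Gain: two commercial reagents.
- Demand: a regiospecific carbon-to-oxygen silyl shift.

**16 ⇒ 14 ⇒ 12.** The O–Si bond and the C4–C18 bond are cut.
- Reason: both arise from the α′ enolate of an enone.
- Gain: an unsubstituted tricyclic cyclopentenone.
- Demand: twice, kinetic deprotonation at C4 and not at the γ-position C5, which holds the only stereocentre.

**12 ⇒ 11.** C5–C10, C4–C19 and C19–C20 are cut (a Pauson–Khand retron, with CO as C19).
- Reason: ring B, the five-membered ring and C5 arise together.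
- Gain: an achiral enyne.
- Demand: enantiofacial control on a benzo-tethered 1,7-enyne.

**11 ⇒ 10 ⇒ 8 + 9.** The C10≡C20 bond is traced to a formyl group, and C7–C8 is cut as an aryl–alkyl cross-coupling.
- Reason: the four-carbon chain arrives at the right oxidation level, so no benzylic oxygen has to be removed and reinstalled.
- Gain: a pentasubstituted bromobenzaldehyde.
- Demand: coupling at a doubly ortho-substituted bromide without touching the aldehyde.

**8 ⇒ 6 ⇒ 5.** C9–C10 (formyl) and C8–Br are cut.
- Reason: with oxygen on C11, C12 and C14 only two ring positions are free. The bromine goes to the one para to O12, and the last C–H, between Br and OMe, is the acidic one.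
- Contrast: with a single donor on C12, C9 would be meta to it and out of reach of electrophilic substitution.
- Demand: low temperature, to keep the ortho-bromoaryllithium from collapsing to an aryne.

**5 ⇒ 4 ⇒ 1 + 2.** C13–C15 is cut.
- Reason: the position between two methoxy groups is the preferred lithiation site.
- Gain: commercial materials.
- Demand: addition must compete with enolisation of 2.

## Other disconnections considered

**Alternative 1:** The cut runs through ring C.
- *Cut:* C8–C14 is formed in the key step. C9–C11 is made just before, by adding the C9 alkenyl-metal from the ring A/B lactone iodide A1 to the ketone-like carbonyl of 3-isopropyl-4-methoxycyclobutene-1,2-dione A2.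
- *Forward key step:* heating the adduct, the 4-alkenyl-4-hydroxycyclobutenone A3, should open the four-membered ring to a dienylketene. This closes by 6π electrocyclisation between C8 and the ketene carbon C14 and tautomerises to hydroquinone A4.
- *In favour:* the ring expansion is a known pericyclic cascade. It places the methoxy group, the isopropyl group and both phenolic oxygens without any regiochemical question, and it is convergent.
- *Against:* it builds the easy part. A1 already contains C4, C5, C10 and the lactone, so the bridgehead problem is only moved elsewhere. A C9 carbanion next to quaternary C10 must also coexist with the lactone carbonyl.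
- *Comparison:*
  - Mechanism: its key step is better secured than step 11.
  - Ring C: two operations are better than steps 1–6.
  - Endgame: it is equal to the chosen plan. A4 still needs oxidation, C6–C7 dehydrogenation, O-demethylation and acetylation, the same four operations that follow 29.
  - Step economy overall: it should be worse, since A1 needs an asymmetric synthesis of its own.

**Alternative 2:** The cut is C4–C5.
- *Forward key step:* the enolate of the propionate in the 4,4-disubstituted naphthalenone A5 adds to C5 of the enone and closes the lactone. This gives the cis-fused lactone tetralone A6.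
- *In favour:* the tether relays the C10 configuration to C5. The C7 ketone needed for the later C6=C7 bond is already there. The undefined C4 centre is harmless, because a later intramolecular alkylation (C3–C4) closes ring A and can only give the bridged arrangement. Every step is standard enolate chemistry.
- *Against:*
  - The absolute configuration rests on an all-carbon quaternary C10 that bears an aryl, a vinyl and two similar oxygenated alkyl groups. This is hard to set catalytically.
  - An ester enolate addition to a hindered neopentyl-type β-carbon is reversible.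
  - The two quaternary centres are made in two separate operations, with protecting-group and activation steps between them.
  - The monomethoxy arene leaves the whole ring C oxidation for the end.
- *Comparison:* in mechanistic security it is the better plan, and in the handling of C7 it is at least equal. In bond economy around C4 and C10 and in the length of the ring C endgame, the chosen plan is better.

**Alternative 3:** The cut is the O–C20 bond, made by C–H functionalisation in the chiral-pool series of podocarpic acid A7.
- *Forward key step:* the 13-isopropyl-12-methoxy-7-oxo C19 primary amide A8 is N-iodinated in situ and photolysed. The amidyl radical abstracts a C20 hydrogen, the C20 iodide is displaced by the amide oxygen, and hydrolysis of the iminolactone gives lactone A9.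
- *In favour:* A7 supplies rings A, B and C and all three stereocentres in the correct absolute sense. The 1,3-diaxial relation of C19 and C20 is ideal for the relay. The 7-oxo group both deactivates the C6 hydrogens and serves later for the C6=C7 bond.
- *Against:*
  - The transfer from C20 runs through a seven-membered transition state and must beat the six-membered one to the β-hydrogen on C2.
  - The hindered axial acid has to be turned into the amide.
  - The isopropyl group has to be added.
  - The monomethoxy ring needs several steps to reach the hydroxyquinone.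
- *Comparison:* in stereochemical security and in the absence of asymmetric catalysis it is clearly better than the chosen plan. In total step count it is probably equal or slightly better. The chosen plan is better only in the ring C endgame and in forming both bridgeheads in one bond-forming event.

Key step: step 11

Remark: abietane numbering is used for all polycyclic compounds; α and β refer to the usual abietane drawing.

Assumption: the sense of induction of the rhodium–BINAP catalyst on enyne 11 cannot be derived with certainty. (S)-BINAP is written for the 5α-H series, and the (R)-ligand is to be taken if the opposite sense is found.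

## Steps

Step 1
Reactants: 1 1,2,4-trimethoxybenzene; 2 acetone
Product: 4 2-(2,3,6-trimethoxyphenyl)propan-2-ol, via 2,3,6-trimethoxyphenyllithium 3 (not isolated)
Conditions: n-BuLi, THF, 0 °C to rt; 2, −78 °C to rt; H2O
Reagents that add atoms: none
Why: Directed ortho-lithiation takes the position flanked by two methoxy groups (future C13), and the aryllithium adds to the ketone (1,2-addition).

Step 2
Reactants: 4 2-(2,3,6-trimethoxyphenyl)propan-2-ol
Product: 5 1,2,4-trimethoxy-3-(propan-2-yl)benzene
Conditions: Et3SiH, CF3CO2H, CH2Cl2, 0 °C to rt
Reagents that add atoms: none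
Why: Ionic hydrogenation; the tertiary benzylic alcohol ionises readily (or dehydrates and is reprotonated) and the cation is reduced by the silane.

Step 3
Reactants: 5 1,2,4-trimethoxy-3-(propan-2-yl)benzene
Product: 6 1-bromo-2,4,5-trimethoxy-3-(propan-2-yl)benzene
Conditions: NBS, MeCN, 0 °C
Reagents that add atoms: N-bromosuccinimide, O=C1CCC(=O)N1Br
Why: Electrophilic aromatic bromination should go to future C8, para to the 12-methoxy and ortho to the 14-methoxy group, the same site at which the parent trimethoxybenzene is substituted. The other free position has only one ortho donor.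

Step 4
Reactants: 6 1-bromo-2,4,5-trimethoxy-3-(propan-2-yl)benzene
Product: 8 2-bromo-3,5,6-trimethoxy-4-(propan-2-yl)benzaldehyde, via 2-bromo-3,5,6-trimethoxy-4-(propan-2-yl)phenyllithium 7 (not isolated)
Conditions: LiN(iPr)2, THF, −78 °C; DMF, −78 to 0 °C; H2O
Reagents that add atoms: N,N-dimethylformamide, CN(C)C=O
Why: Deprotonative ortho-metalation removes the only ring hydrogen, which is acidified by the flanking bromine and methoxy group, and DMF formylates the anion (future C10). The temperature is kept at −78 °C to prevent aryne formation.

Step 5
Reactants: 8 2-bromo-3,5,6-trimethoxy-4-(propan-2-yl)benzaldehyde; 9 but-3-en-1-ylzinc bromide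
Product: 10 2-(but-3-en-1-yl)-3,5,6-trimethoxy-4-(propan-2-yl)benzaldehyde
Conditions: Pd(OAc)2 (cat.), SPhos, THF, rt to 50 °C
Reagents that add atoms: none
Why: Negishi coupling; the ortho formyl group speeds oxidative addition, and the bulky biaryl phosphine favours reductive elimination over β-hydride elimination at the hindered centre. Alkylzinc halides do not add to the aldehyde.

Step 6
Reactants: 10 2-(but-3-en-1-yl)-3,5,6-trimethoxy-4-(propan-2-yl)benzaldehyde
Product: 11 1-(but-3-en-1-yl)-2-ethynyl-3,4,6-trimethoxy-5-(propan-2-yl)benzene
Conditions: dimethyl (1-diazo-2-oxopropyl)phosphonate, K2CO3, MeOH, rt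
Reagents that add atoms: dimethyl (1-diazo-2-oxopropyl)phosphonate, COP(=O)(OC)C(=[N+]=[N-])C(C)=O
Why: Ohira–Bestmann (Seyferth–Gilbert) homologation of a non-enolisable aldehyde supplies C20; the terminal alkene is inert.

Step 7
Reactants: 11 1-(but-3-en-1-yl)-2-ethynyl-3,4,6-trimethoxy-5-(propan-2-yl)benzene
Product: 12 (3aS)-6,8,9-trimethoxy-7-(propan-2-yl)-3,3a,4,5-tetrahydro-2H-cyclopenta[a]naphthalen-2-one (C3a = abietane C5; H-5 α)
Conditions: [Rh(CO)2Cl]2 (cat.), (S)-BINAP, AgOSO2CF3 (cat.), CO (1 atm), THF, 90 °C
Reagents that add atoms: carbon monoxide, [C-]#[O+]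
Why: Catalytic enantioselective Pauson–Khand reaction; oxidative cyclisation joins C10 to C5, and CO insertion with reductive elimination places C19 between C20 and C4. The benzo tether holds the two ends of the 1,7-enyne together. C5, the only new stereocentre, is set by the chiral diphosphine in the oxidative cyclisation.

Step 8
Reactants: 12 (3aS)-tricyclic enone
Product: 14 (3S,3aS)-6,8,9-trimethoxy-3-methyl-7-(propan-2-yl)-3,3a,4,5-tetrahydro-2H-cyclopenta[a]naphthalen-2-one (methyl cis to H-3a), via lithium cross-conjugated dienolate 13 (not isolated)
Conditions: LiN(iPr)2, THF, −78 °C; MeI, −78 to −40 °C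
Reagents that add atoms: iodomethane, CI
Why: Kinetic α′-deprotonation of the enone followed by SN2 methylation anti to the C6 methylene installs C18. The new C4 centre is of no consequence, because C4 becomes sp2 in the next step.

Step 9
Reactants: 14 (3S,3aS)-3-methyl enone
Product: 16 (3aR)-6,8,9-trimethoxy-3-methyl-7-(propan-2-yl)-2-(triisopropylsilyloxy)-4,5-dihydro-3aH-cyclopenta[a]naphthalene (diene C4=C19–C20=C10; H-5 α), via lithium dienolate 15 (not isolated)
Conditions: LiN(iPr)2, THF, −78 °C; iPr3SiOSO2CF3, −78 °C; cold pentane/aq. NaHCO3, short Et3N-deactivated silica plug, used at once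
Reagents that add atoms: triisopropylsilyl trifluoromethanesulfonate, CC(C)[Si](OS(=O)(=O)C(F)(F)F)(C(C)C)C(C)C
Why: A second kinetic α′-deprotonation and O-silylation give the cross-conjugated silyl dienol ether, which is the ring B-fused 2-siloxycyclopentadiene. A 2-siloxy group and low temperature are expected to slow the 1,5-hydrogen shift. C5 is not touched (its descriptor changes only through ligand priorities).

Step 10
Reactants: 17 chloroacetyl chloride; 18 (trimethylsilyl)methylmagnesium chloride
Product: 20 3-chloro-2-(trimethylsilyloxy)prop-1-ene, via 1-chloro-3-(trimethylsilyl)propan-2-one 19 (not isolated)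
Conditions: CuI (cat.), Et2O, −78 °C; filtration, then neat, 100–120 °C, distillation
Reagents that add atoms: none
Why: Copper-catalysed acylation of the Grignard reagent gives the β-ketosilane, and its thermal 1,3 carbon-to-oxygen silyl shift (Brook-type rearrangement) delivers the terminal silyl enol ether regiospecifically. Direct silylation of chloroacetone would enolise towards the chlorinated carbon.

Step 11
Reactants: 16 (3aR)-siloxycyclopentadiene; 20 3-chloro-2-(trimethylsilyloxy)prop-1-ene
Product: 23 11,12,14-trimethoxy-19-(triisopropylsilyloxy)-19,20-cycloabieta-8,11,13,19-tetraen-2-one (5α-H; C19=C20 bridge β; C18 methyl on C4), via 2-(trimethylsilyloxy)allyl cation 21 (not isolated), via O-silyl oxocarbenium ion 22 (not isolated)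
Conditions: AgClO4, 2,6-di-tert-butyl-4-methylpyridine, MeNO2–CH2Cl2, −40 to 0 °C, dark; aq. NaHCO3
Reagents that add atoms: none
Why: Proposed new method: monovalent silver abstracts chloride from 20 to give cation 21, which is attacked by C4, the most nucleophilic carbon of the silyl dienol ether; the resulting C19-siloxyallyl cation, delocalised to benzylic C10, is captured at C10 by the enol ether carbon C1, concertedly or in two fast stages, and loss of Me3Si from 22 unmasks the C2 ketone. The closest known reaction type is the silver-promoted (4+3) cycloaddition of 2-alkoxy- and 2-siloxyallyl cations with cyclopentadiene and furan, which has not been shown for a ring-fused 2-siloxycyclopentadiene substituted at both termini. Ring A is closed by this intermolecular (4+3) annulation, with both bonds forming suprafacially on one diene face, so that the six-membered ring C1–C5/C10 and the seven-membered ring through C19=C20 arise together as a bicyclo[3.2.1]octene. C4 and C10 are the bridgeheads of the new bicycle, so their mutual relation is fixed by the ring and their relation to C5 depends only on the face of attack. The C6 methylene on sp3 C5 shields one face, so the cation should enter on the face that carries H-5, which leaves H-5 over the C1–C3 bridge (trans A/B) and C6 over the C19=C20 bridge. The C3 unit is unsubstituted and symmetric, so no regiochemical or endo/exo question arises; what is needed is periselectivity for (4+3) closure over loss of silicon, loss of a proton or five-ring closure at C19. This is served by the robust iPr3Si group on the diene oxygen against the labile Me3Si group on the cation, by the hindered pyridine buffer, and by the fully substituted arene, which offers no site for Friedel–Crafts attack.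

Step 12
Reactants: 23 bridged C2 ketone
Product: 24 C2 4-methylbenzenesulfonylhydrazone of 23 (E/Z mixture at C=N)
Conditions: TsNHNH2, EtOH, 50 °C
Reagents that add atoms: 4-methylbenzenesulfonohydrazide, Cc1ccc(cc1)S(=O)(=O)NN
Why: Hydrazone condensation at the only carbonyl group; the nearly neutral medium should leave the bulky silyl enol ether intact.

Step 13
Reactants: 24 C2 tosylhydrazone
Product: 26 11,12,14-trimethoxy-19-(triisopropylsilyloxy)-19,20-cycloabieta-8,11,13,19-tetraene (5α-H; C19=C20 bridge β), via N-boryl tosylhydrazine 25 (not isolated)
Conditions: catecholborane, CHCl3, −10 °C; NaOAc·3H2O, reflux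
Reagents that add atoms: none
Why: Caglioti-type deoxygenation; hydride adds to C=N, acetate induces loss of sulfinate, and the alkyl diazene extrudes nitrogen to leave CH2. The conditions are non-acidic, and the isolated enol ether double bond cannot transpose.

Step 14
Reactants: 26 deoxygenated silyl enol ether
Product: 29 (4S,5R,10R)-11,12,14-trimethoxyabieta-8,11,13-trien-19,20-olide, via 20-oxo 19-silyl ester 27 (not isolated), via 20-hydroxy 19-acid 28 (not isolated)
Conditions: O3, CH2Cl2–MeOH, −78 °C, Sudan red 7B end point; NaBH4, −78 °C to rt; 1 M HCl
Reagents that add atoms: ozone, [O-][O+]=O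
Why: Ozonolysis of a silyl enol ether; the electron-rich C19=C20 bond reacts before the arene and is cleaved to a C19 silyl ester and a C20 aldehyde. Borohydride reduces the aldehyde, the silyl ester falls off in the basic methanol, and the 1,3-diaxial hydroxy acid lactonises on acidification. No stereocentre is touched.

Step 15
Reactants: 29 trimethoxy lactone
Product: 30 (4S,5R,10R)-11,12,14-trimethoxyabieta-6,8,11,13-tetraen-19,20-olide
Conditions: DDQ, 1,4-dioxane, 80 °C
Reagents that add atoms: none
Why: Quinone dehydrogenation; hydride is abstracted from C7, which is benzylic and para/ortho to two methoxy groups, and H-6 is then lost. Quaternary C10 blocks aromatisation, and the isopropyl methine, held in the arene plane between two methoxy groups, is poorly aligned for abstraction.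

Step 16
Reactants: 30 6,7-dehydro trimethoxy lactone
Product: 31 (4S,5R,10R)-12-methoxy-11,14-dioxoabieta-6,8,12-trien-19,20-olide
Conditions: (NH4)2Ce(NO3)6, MeCN–H2O, 0 °C
Reagents that add atoms: water, O
Why: Oxidative demethylation by tetravalent cerium; the 1,4-related methoxy groups on C11 and C14 leave as methanol while water supplies the carbonyl oxygens. This gives the para-quinone and keeps the 12-methoxy group as a vinylogous ester.

Step 17
Reactants: 31 methoxyquinone lactone
Product: 32 (4S,5R,10R)-12-hydroxy-11,14-dioxoabieta-6,8,12-trien-19,20-olide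
Conditions: BBr3, CH2Cl2, −78 to −20 °C; H2O
Reagents that add atoms: none
Why: Lewis acid ether cleavage; boron binds at the C11 carbonyl/12-methoxy site and bromide removes the methyl group. The hindered lactone should survive the low temperature, and the absence of base protects H-5.

Step 18
Reactants: 32 hydroxyquinone lactone
Product: 33 (4S,5R,10R)-12-acetoxy-11,14-dioxoabieta-6,8,12-trien-19,20-olide (target)
Conditions: Ac2O, pyridine, DMAP (cat.), CH2Cl2, 0 °C
Reagents that add atoms: acetic anhydride, CC(=O)OC(C)=O
Why: O-acylation of the acidic hydroxyquinone under mild conditions, done last because the product is a vinylogous anhydride.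

## Compound list

1 | 1,2,4-trimethoxybenzene | COc1ccc(OC)c(OC)c1 | starting material
2 | acetone | CC(C)=O | starting material
3 | 2,3,6-trimethoxyphenyllithium | [Li]c1c(OC)ccc(OC)c1OC | intermediate
4 | 2-(2,3,6-trimethoxyphenyl)propan-2-ol | CC(C)(O)c1c(OC)ccc(OC)c1OC | intermediate
5 | 1,2,4-trimethoxy-3-(propan-2-yl)benzene | CC(C)c1c(OC)ccc(OC)c1OC | intermediate
6 | 1-bromo-2,4,5-trimethoxy-3-(propan-2-yl)benzene | CC(C)c1c(OC)c(Br)cc(OC)c1OC | intermediate
7 | 2-bromo-3,5,6-trimethoxy-4-(propan-2-yl)phenyllithium | CC(C)c1c(OC)c(Br)c([Li])c(OC)c1OC | intermediate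
8 | 2-bromo-3,5,6-trimethoxy-4-(propan-2-yl)benzaldehyde | CC(C)c1c(OC)c(Br)c(C=O)c(OC)c1OC | intermediate
9 | but-3-en-1-ylzinc bromide | C=CCC[Zn]Br | starting material
10 | 2-(but-3-en-1-yl)-3,5,6-trimethoxy-4-(propan-2-yl)benzaldehyde | CC(C)c1c(OC)c(CCC=C)c(C=O)c(OC)c1OC | intermediate
11 | 1-(but-3-en-1-yl)-2-ethynyl-3,4,6-trimethoxy-5-(propan-2-yl)benzene | CC(C)c1c(OC)c(CCC=C)c(C#C)c(OC)c1OC | intermediate
12 | (3aS)-6,8,9-trimethoxy-7-(propan-2-yl)-3,3a,4,5-tetrahydro-2H-cyclopenta[a]naphthalen-2-one | O=C1C=C2[C@H](C1)CCc1c(OC)c(C(C)C)c(OC)c(OC)c12 | intermediate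
13 | lithium cross-conjugated dienolate of 12 | [Li]OC1=C[C@@H]2CCc3c(OC)c(C(C)C)c(OC)c(OC)c3C2=C1 | intermediate
14 | (3S,3aS)-3-methyl derivative of 12 (methyl cis to H-3a) | C[C@@H]1C(=O)C=C2[C@H]1CCc1c(OC)c(C(C)C)c(OC)c(OC)c12 | intermediate
15 | lithium dienolate of 14 | CC1=C(O[Li])C=C2[C@H]1CCc1c(OC)c(C(C)C)c(OC)c(OC)c12 | intermediate
16 | (3aR)-6,8,9-trimethoxy-3-methyl-7-(propan-2-yl)-2-(triisopropylsilyloxy)-4,5-dihydro-3aH-cyclopenta[a]naphthalene | CC1=C(O[Si](C(C)C)(C(C)C)C(C)C)C=C2[C@H]1CCc1c(OC)c(C(C)C)c(OC)c(OC)c12 | intermediate
17 | chloroacetyl chloride | ClCC(=O)Cl | starting material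
18 | (trimethylsilyl)methylmagnesium chloride | C[Si](C)(C)C[Mg]Cl | starting material
19 | 1-chloro-3-(trimethylsilyl)propan-2-one | C[Si](C)(C)CC(=O)CCl | intermediate
20 | 3-chloro-2-(trimethylsilyloxy)prop-1-ene | C=C(O[Si](C)(C)C)CCl | intermediate
21 | 2-(trimethylsilyloxy)allyl cation (perchlorate ion pair) | C=C(O[Si](C)(C)C)[CH2+].[O-]Cl(=O)(=O)=O | intermediate
22 | O-trimethylsilyl oxocarbenium ion of 23 (perchlorate ion pair) | CC(C)c1c(OC)c2c(c(OC)c1OC)[C@]13CC(=[O+][Si](C)(C)C)C[C@](C)(C(O[Si](C(C)C)(C(C)C)C(C)C)=C1)[C@@H]3CC2.[O-]Cl(=O)(=O)=O | intermediate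
23 | 11,12,14-trimethoxy-19-(triisopropylsilyloxy)-19,20-cycloabieta-8,11,13,19-tetraen-2-one (5α-H) | CC(C)c1c(OC)c2c(c(OC)c1OC)[C@]13CC(=O)C[C@](C)(C(O[Si](C(C)C)(C(C)C)C(C)C)=C1)[C@@H]3CC2 | intermediate
24 | C2 tosylhydrazone of 23 | CC(C)c1c(OC)c2c(c(OC)c1OC)[C@]13CC(=NNS(=O)(=O)c4ccc(C)cc4)C[C@](C)(C(O[Si](C(C)C)(C(C)C)C(C)C)=C1)[C@@H]3CC2 | intermediate
25 | C2 N-(1,3,2-benzodioxaborol-2-yl)-N′-tosylhydrazine | CC(C)c1c(OC)c2c(c(OC)c1OC)[C@]13CC(N(NS(=O)(=O)c4ccc(C)cc4)B4Oc5ccccc5O4)C[C@](C)(C(O[Si](C(C)C)(C(C)C)C(C)C)=C1)[C@@H]3CC2 | intermediate
26 | 11,12,14-trimethoxy-19-(triisopropylsilyloxy)-19,20-cycloabieta-8,11,13,19-tetraene (5α-H) | CC(C)c1c(OC)c2c(c(OC)c1OC)[C@]13CCC[C@](C)(C(O[Si](C(C)C)(C(C)C)C(C)C)=C1)[C@@H]3CC2 | intermediate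
27 | triisopropylsilyl 11,12,14-trimethoxy-20-oxoabieta-8,11,13-trien-19-oate | CC(C)c1c(OC)c2c(c(OC)c1OC)[C@@]1(C=O)CCC[C@](C)(C(=O)O[Si](C(C)C)(C(C)C)C(C)C)[C@@H]1CC2 | intermediate
28 | 20-hydroxy-11,12,14-trimethoxyabieta-8,11,13-trien-19-oic acid | CC(C)c1c(OC)c2c(c(OC)c1OC)[C@@]1(CO)CCC[C@](C)(C(=O)O)[C@@H]1CC2 | intermediate
29 | (4S,5R,10R)-11,12,14-trimethoxyabieta-8,11,13-trien-19,20-olide | CC(C)c1c(OC)c2c(c(OC)c1OC)[C@]13CCC[C@](C)(C(=O)OC1)[C@@H]3CC2 | intermediate
30 | (4S,5R,10R)-11,12,14-trimethoxyabieta-6,8,11,13-tetraen-19,20-olide | CC(C)c1c(OC)c2c(c(OC)c1OC)[C@]13CCC[C@](C)(C(=O)OC1)[C@@H]3C=C2 | intermediate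
31 | (4S,5R,10R)-12-methoxy-11,14-dioxoabieta-6,8,12-trien-19,20-olide | COC1=C(C(C)C)C(=O)C2=C(C1=O)[C@]13CCC[C@](C)(C(=O)OC1)[C@@H]3C=C2 | intermediate
32 | (4S,5R,10R)-12-hydroxy-11,14-dioxoabieta-6,8,12-trien-19,20-olide | OC1=C(C(C)C)C(=O)C2=C(C1=O)[C@]13CCC[C@](C)(C(=O)OC1)[C@@H]3C=C2 | intermediate
33 | (4S,5R,10R)-12-acetoxy-11,14-dioxoabieta-6,8,12-trien-19,20-olide | CC(=O)OC1=C(C(C)C)C(=O)C2=C(C1=O)[C@]13CCC[C@](C)(C(=O)OC1)[C@@H]3C=C2 | target

## Step count and least certain steps

Total step count: 18. Longest linear sequence: 17 (steps 1–9 and 11–18). Step 10 is a one-step side branch.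

**Step 11 (key step).**
- Most likely failure: an interrupted cycloaddition. After the C3–C4 bond has formed, the well-stabilised siloxyallyl/benzyl cation may lose silicon or a proton, or close a five-membered ring at C19, faster than C1 reaches the hindered C10.
- Further risks: ionisation of a primary chloride may be slow. Monovalent silver in a weakly coordinating solvent may oxidise the very electron-rich diene by single-electron transfer. Poor facial selectivity is the lesser concern.
- Fallback (known chemistry): it sets out from 14.
  - Kinetic enolate formation and alkylation with excess 1,3-diiodopropane, anti to C6, should give the 3-(3-iodopropyl)-3-methyl enone F1.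
  - An intramolecular Giese radical conjugate addition (Bu3SnH, AIBN, benzene, reflux) would then join C1 to the β-carbon C10 on the face fixed by the tether, giving the bridged C19 ketone F2.
  - Deprotonation at C20, the only enolisable position, and silylation with iPr3SiOSO2CF3 returns to the route at 26.

**Step 7.**
- Most likely failure: sluggish cyclisation of a 1,7-enyne, oligomerisation of the terminal alkyne at the metal, and insufficient enantiofacial discrimination. The asymmetric rhodium system is best established for 1,6-enynes with substituted alkynes.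
- Fallback: from 11, a stoichiometric cobalt-mediated Pauson–Khand reaction (Co2(CO)8, CH2Cl2, then N-methylmorpholine N-oxide) should give the racemic tricyclic enone F3.
  - F3 is resolved by preparative chromatography on a chiral stationary phase.
  - The unwanted antipode can be racemised with base through the extended dienolate and recycled.
  - The (3aS) enantiomer is 12.

**Step 9.**
- Most likely failure: deprotonation at the γ-position C5 instead of the hindered C4 methine, or a 1,5-hydrogen shift during handling. Either would erase C5 and move the diene termini.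
- Fallback: from 12, generate the enolate regiospecifically by reduction instead of deprotonation.
  - α′-Aminomethylation (LiN(iPr)2, then dimethylmethyleneiminium iodide) gives the Mannich base F4.
  - Quaternisation with MeI and elimination with NaHCO3 gives the α′-methylene dienone F5.
  - Conjugate hydride addition to the unhindered exocyclic enone with LiBH(s-Bu)3 at −78 °C, followed by trapping with iPr3SiOSO2CF3, returns to 16. Step 8 is bypassed.

**Step 14.**
- Most likely failure: competing attack of ozone on the pentasubstituted, very electron-rich arene if the end point is overshot.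
- Fallback: from 26, run the cleavage in stages.
  - Rubottom oxidation (mCPBA, NaHCO3, then Bu4NF) gives the 20-hydroxy C19 ketone F6 (C20 epimers, of no consequence).
  - Periodate cleavage (NaIO4, THF–H2O) gives the 20-oxo 19-acid F7.
  - NaBH4 reduction and acidification return to 29.

**Step 15.**
- Most likely failure: unselective hydride abstraction, adduct formation between the benzylic cation and the reduced quinone, or over-oxidation. The styrene may also be damaged in the cerium oxidation that follows.
- Fallback: from 29, invert the order.
  - Oxidative demethylation with (NH4)2Ce(NO3)6 gives the ring B-saturated methoxyquinone F8.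
  - Radical bromination at C7 (NBS, light, PhCF3) gives the 7α-bromide F9.
  - Elimination with Li2CO3 in DMF returns to the route at 31.

## Further compounds

F1 | step 11 | (3S,3aR)-3-(3-iodopropyl)-3-methyl enone (chain cis to H-3a) | ICCC[C@]1(C)C(=O)C=C2[C@H]1CCc1c(OC)c(C(C)C)c(OC)c(OC)c12
F2 | step 11 | 11,12,14-trimethoxy-19,20-cycloabieta-8,11,13-trien-19-one (5α-H) | CC(C)c1c(OC)c2c(c(OC)c1OC)[C@]13CCC[C@](C)(C(=O)C1)[C@@H]3CC2
F3 | step 7 | racemic 6,8,9-trimethoxy-7-(propan-2-yl)-3,3a,4,5-tetrahydro-2H-cyclopenta[a]naphthalen-2-one | O=C1C=C2C(C1)CCc1c(OC)c(C(C)C)c(OC)c(OC)c12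
F4 | step 9 | 3-[(dimethylamino)methyl] derivative of 12 (substituent cis to H-3a) | CN(C)C[C@@H]1C(=O)C=C2[C@H]1CCc1c(OC)c(C(C)C)c(OC)c(OC)c12
F5 | step 9 | 3-methylidene derivative of 12 | C=C1C(=O)C=C2[C@H]1CCc1c(OC)c(C(C)C)c(OC)c(OC)c12
F6 | step 14 | 20-hydroxy-11,12,14-trimethoxy-19,20-cycloabieta-8,11,13-trien-19-one (C20 epimers) | CC(C)c1c(OC)c2c(c(OC)c1OC)[C@]13CCC[C@](C)(C(=O)C1O)[C@@H]3CC2
F7 | step 14 | 11,12,14-trimethoxy-20-oxoabieta-8,11,13-trien-19-oic acid | CC(C)c1c(OC)c2c(c(OC)c1OC)[C@@]1(C=O)CCC[C@](C)(C(=O)O)[C@@H]1CC2
F8 | step 15 | 12-methoxy-11,14-dioxoabieta-8,12-dien-19,20-olide | COC1=C(C(C)C)C(=O)C2=C(C1=O)[C@]13CCC[C@](C)(C(=O)OC1)[C@@H]3CC2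
F9 | step 15 | 7α-bromo-12-methoxy-11,14-dioxoabieta-8,12-dien-19,20-olide | COC1=C(C(C)C)C(=O)C2=C(C1=O)[C@]13CCC[C@](C)(C(=O)OC1)[C@@H]3C[C@H]2Br
A1 | alternative 1 | ring A/B lactone C9 alkenyl iodide | IC2[C@]13CCC[C@](C)(C(=O)OC1)[C@@H]3CCC=2
A2 | alternative 1 | 3-isopropyl-4-methoxycyclobut-3-ene-1,2-dione | COC1=C(C(C)C)C(=O)C1=O
A3 | alternative 1 | 4-alkenyl-4-hydroxy-2-isopropyl-3-methoxycyclobutenone (carbinol epimers) | COC1=C(C(C)C)C(=O)C1(O)C2[C@]13CCC[C@](C)(C(=O)OC1)[C@@H]3CCC=2
A4 | alternative 1 | 11,14-dihydroxy-12-methoxyabieta-8,11,13-trien-19,20-olide | COc1c(C(C)C)c(O)c2c(c1O)[C@]13CCC[C@](C)(C(=O)OC1)[C@@H]3CC2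
A5 | alternative 2 | 4,4-disubstituted naphthalen-1(4H)-one C20 propionate | CCC(=O)OC[C@]1(CCCO[Si](C)(C)C(C)(C)C)C=CC(=O)c2cc(C(C)C)c(OC)cc21
A6 | alternative 2 | cis-fused δ-lactone tetralone (C4 epimers) | CC(C)c1cc2c(cc1OC)[C@]1(CCCO[Si](C)(C)C(C)(C)C)COC(=O)C(C)[C@@H]1CC2=O
A7 | alternative 3 | podocarpic acid | Oc1ccc2c(c1)[C@@]1(C)CCC[C@](C)(C(=O)O)[C@@H]1CC2
A8 | alternative 3 | 13-isopropyl-12-methoxy-7-oxopodocarpa-8,11,13-trien-19-amide | CC(C)c1cc2c(cc1OC)[C@@]1(C)CCC[C@](C)(C(N)=O)[C@@H]1CC2=O
A9 | alternative 3 | 13-isopropyl-12-methoxy-7-oxopodocarpa-8,11,13-trien-19,20-olide | CC(C)c1cc2c(cc1OC)[C@]13CCC[C@](C)(C(=O)OC1)[C@@H]3CC2=O
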